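**Retrosynthetic overview**
1. 19 ⇒ cross-metathesis (C12=C13) of the allyl-decalin diol 13 with (S)-tulipalin B 18; the lactone ring and C14 come from the chiral-pool lactone 14.
2. 13 ⇒ LiAlH4 reduction (C3 carbinol, C19 carbinol, auxiliary released) of 12 ⇐ C4 methylation of the bicyclic β-keto ester 11.
3. 11 ⇒ one oxidative radical bicyclization of the acyclic trienyl β-keto ester 8: bonds C4–C5 and C10–C9 close rings A and B together and the C8=C17 alkene forms in the same operation, with a (−)-8-phenylmenthyl ester fixing the absolute sense.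
4. 8 ⇒ acetoacetate dianion (from 6) + allylic bromide 4; 4 ⇐ geranyl acetate 1 by allylic oxidation, vinylation and bromination.
5. Ring order: the lactone ring is bought (14); ring A then ring B close within the single cascade of step 6; no ring is formed afterwards.

Assumption: C1–C20 follow labdane numbering, α/β refer to the usual ent-labdane drawing of andrographolide (C20 methyl α, H5 β), and compound numbers follow the order of first appearance in the forward route.

**Route**

Step 1
Reactants: 1 geranyl acetate [(2E)-3,7-dimethylocta-2,6-dien-1-yl acetate]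
Product: 2 (2E,6E)-8-hydroxy-3,7-dimethylocta-2,6-dien-1-yl acetate
Conditions: SeO2 (5 mol %), salicylic acid (10 mol %), t-BuOOH (3 equiv), CH2Cl2, 25 °C
Reagents that add atoms: tert-butyl hydroperoxide CC(C)(C)OO (its oxygen is passed on by the SeO2 catalyst)
Why: Catalytic SeO2 allylic oxidation (ene reaction then 2,3-sigmatropic shift) attacks the electron-rich terminal alkene at its E-methyl group because the 2,3-alkene is deactivated by the allylic acetate, so the (6E)-alcohol forms and no stereocentre is created.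

Step 2
Reactants: 2 (2E,6E)-8-hydroxy-3,7-dimethylocta-2,6-dien-1-yl acetate
Product: 3 (2E,6E)-2,6-dimethyldeca-2,6,9-trien-1-ol
Conditions: Bu3SnCH=CH2 (1.2 equiv), Pd(dba)2 (3 mol %), LiCl (3 equiv), DMF, 25 °C
Reagents that add atoms: tributyl(vinyl)stannane C=C[Sn](CCCC)(CCCC)CCCC
Why: Stille-type allylic coupling in which zerovalent palladium ionises only the allylic acetate (the free allylic alcohol is inert) and the vinyl group is delivered to the unhindered primary terminus of the π-allyl with retention of the E geometry, giving the skipped diene.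

Step 3
Reactants: 3 (2E,6E)-2,6-dimethyldeca-2,6,9-trien-1-ol
Product: 4 (4E,8E)-10-bromo-5,9-dimethyldeca-1,4,8-triene
Conditions: CBr4 (1.2 equiv), PPh3 (1.25 equiv), CH2Cl2, 0 °C
Reagents that add atoms: carbon tetrabromide BrC(Br)(Br)Br
Why: Appel reaction under neutral conditions converts the primary allylic alcohol into the bromide by SN2 displacement of the oxyphosphonium group without allylic transposition or alkene isomerisation.

Step 4
Reactants: 5 (−)-8-phenylmenthol [(1R,2S,5R)-5-methyl-2-(2-phenylpropan-2-yl)cyclohexan-1-ol]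
Product: 6 (1R,2S,5R)-5-methyl-2-(2-phenylpropan-2-yl)cyclohexyl 3-oxobutanoate
Conditions: 2,2,6-trimethyl-4H-1,3-dioxin-4-one (1.5 equiv), xylene, 140 °C, acetone distilled off
Reagents that add atoms: 2,2,6-trimethyl-4H-1,3-dioxin-4-one CC1=CC(=O)OC(C)(C)O1
Why: Thermal retro-hetero-Diels–Alder of the dioxinone releases acetylketene, which acetoacetylates even this hindered secondary alcohol cleanly and leaves the three stereocentres of the auxiliary untouched.

Step 5
Reactants: 6 (1R,2S,5R)-5-methyl-2-(2-phenylpropan-2-yl)cyclohexyl 3-oxobutanoate; 4 (4E,8E)-10-bromo-5,9-dimethyldeca-1,4,8-triene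
Product: 8 (1R,2S,5R)-5-methyl-2-(2-phenylpropan-2-yl)cyclohexyl (6E,10E)-6,10-dimethyl-3-oxotetradeca-6,10,13-trienoate, via dilithium bis-enolate 7 (not isolated)
Conditions: LiN(i-Pr)2 (2.1 equiv), THF, 0 °C; then 4, 0 °C; then 1 M HCl
Reagents that add atoms: none
Why: Acetoacetate dianion (Weiler) alkylation in which the more basic terminal carbanion displaces the primary allylic bromide by SN2 at the γ-carbon only, so both E-alkenes and the terminal vinyl group are carried over unchanged.

Step 6
Reactants: 8 (1R,2S,5R)-5-methyl-2-(2-phenylpropan-2-yl)cyclohexyl (6E,10E)-6,10-dimethyl-3-oxotetradeca-6,10,13-trienoate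
Product: 11 (1R,2S,5R)-5-methyl-2-(2-phenylpropan-2-yl)cyclohexyl (1R,4aR,5R,8aR)-4a-methyl-6-methylidene-2-oxo-5-(prop-2-en-1-yl)decahydronaphthalene-1-carboxylate (3-oxo-8(17)-ene with 5β-H and 10α-CH3 and 9α-allyl and equatorial 4β-ester), via monocyclic C10 radical 9 (not isolated), via bicyclic C8 radical 10 (not isolated)
Conditions: Mn(OAc)3·2H2O (2.2 equiv), Cu(OAc)2·H2O (1.0 equiv), Yb(OTf)3 (1.0 equiv), CF3CH2OH–AcOH (4:1), degassed, −5 to 0 °C
Reagents that add atoms: none
Why: Oxidative radical polyene bicyclization in which trivalent manganese oxidises the Yb(OTf)3-chelated β-keto ester to the C4 radical, the phenyl ring of the auxiliary stacks over and blocks one face of the chelate, 6-endo attack on C5 and then of the C10 radical on C9 through a chair–chair array of the E,E-diene sets 5β-H, 10α-CH3 and the equatorial 9α-allyl group in the ent series, and divalent copper traps the tertiary C8 radical and eliminates towards the methyl group to give the exocyclic alkene.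

Step 7
Reactants: 11 the bicyclic β-keto ester from step 6
Product: 12 (1R,2S,5R)-5-methyl-2-(2-phenylpropan-2-yl)cyclohexyl (1S,4aS,5R,8aS)-1,4a-dimethyl-6-methylidene-2-oxo-5-(prop-2-en-1-yl)decahydronaphthalene-1-carboxylate (4β-CH3 equatorial and 4α-ester axial)
Conditions: MeI (5 equiv), K2CO3 (3 equiv), acetone, 50 °C
Reagents that add atoms: iodomethane CI
Why: C-Alkylation of the β-keto ester enolate takes place on the β face, anti to the axial 10α-methyl group and anti to the phenyl group of the auxiliary, which puts the new methyl group equatorial (C18) and the ester axial (future C19) at the C4 quaternary stereocentre.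

Step 8
Reactants: 12 the C4-methylated keto ester from step 7
Product: 13 (1R,2R,4aS,5R,8aS)-1-(hydroxymethyl)-1,4a-dimethyl-6-methylidene-5-(prop-2-en-1-yl)decahydronaphthalen-2-ol (3α,19-diol)
Conditions: LiAlH4 (4 equiv), THF, 0 to 66 °C; then H2O, aq. NaOH
Reagents that add atoms: none
Why: LiAlH4 reduction in which hydride reaches the C3 ketone along the axial trajectory from the β face (the α face is screened by the axial C4 ester) to give the equatorial 3α-alcohol, while the same reagent reduces the neopentyl ester to the C19 carbinol and releases the auxiliary for recovery.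

Step 9
Reactants: 14 (S)-3-hydroxy-γ-butyrolactone [(4S)-4-hydroxyoxolan-2-one]
Product: 16 (3S,4S)-3-[(dimethylamino)methyl]-4-hydroxyoxolan-2-one, via dilithium lactone dianion 15 (not isolated)
Conditions: LiN(i-Pr)2 (2.2 equiv), THF, −78 °C; then CH2=NMe2+ I− (1.2 equiv), −78 to 0 °C; then AcOH
Reagents that add atoms: dimethyl(methylidene)ammonium iodide C=[N+](C)C.[I-]
Why: Mannich reaction of the alkoxide–enolate dianion, which cannot undergo β-elimination because it would have to expel oxide, with the iminium ion adding anti to the alkoxide to give the trans product and the carbinol stereocentre untouched.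

Step 10
Reactants: 16 (3S,4S)-3-[(dimethylamino)methyl]-4-hydroxyoxolan-2-one
Product: 18 (S)-tulipalin B [(4S)-4-hydroxy-3-methylideneoxolan-2-one], via trimethylammonium iodide 17 (not isolated)
Conditions: MeI (5 equiv), MeOH, 25 °C; then NaHCO3, CH2Cl2–H2O, 25 °C
Reagents that add atoms: none
Why: Exhaustive N-methylation followed by E1cB (Hofmann-type) loss of trimethylamine installs the exocyclic methylene under conditions that neither eliminate nor epimerise the 4-hydroxyl group.

Step 11
Reactants: 13 the 3α,19-diol from step 8; 18 (S)-tulipalin B (3 equiv)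
Product: 19 andrographolide
Conditions: second-generation Hoveyda–Grubbs catalyst RuCl2(H2IMes)(=CH-C6H4-2-O-i-Pr) (10 mol %), 2,6-dichloro-1,4-benzoquinone (20 mol %), CH2Cl2, 40 °C
Reagents that add atoms: none
Why: Olefin cross-metathesis between the unhindered monosubstituted alkene of 13 and the 1,1-disubstituted acrylate-type alkene of 18 (the hindered C8 exocyclic alkene is a spectator) gives the trisubstituted alkylidene lactone in its more stable E form with H12 syn to the carbonyl, C14 is carried in from 18, and the benzoquinone suppresses ruthenium hydride isomerisation.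

**Compound list**

1 | geranyl acetate | CC(C)=CCC/C(C)=C/COC(C)=O | starting material
2 | (2E,6E)-8-hydroxy-3,7-dimethylocta-2,6-dien-1-yl acetate | OC/C(C)=C/CC/C(C)=C/COC(C)=O | intermediate
3 | (2E,6E)-2,6-dimethyldeca-2,6,9-trien-1-ol | OC/C(C)=C/CC/C(C)=C/CC=C | intermediate
4 | (4E,8E)-10-bromo-5,9-dimethyldeca-1,4,8-triene | BrC/C(C)=C/CC/C(C)=C/CC=C | intermediate
5 | (−)-8-phenylmenthol, (1R,2S,5R)-5-methyl-2-(2-phenylpropan-2-yl)cyclohexan-1-ol | O[C@@H]1C[C@H](C)CC[C@H]1C(C)(C)c1ccccc1 | starting material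
6 | (1R,2S,5R)-5-methyl-2-(2-phenylpropan-2-yl)cyclohexyl 3-oxobutanoate | CC(=O)CC(=O)O[C@@H]1C[C@H](C)CC[C@H]1C(C)(C)c1ccccc1 | intermediate
7 | dilithium bis-enolate (dianion) of 6 | C=C([O-])C=C([O-])O[C@@H]1C[C@H](C)CC[C@H]1C(C)(C)c1ccccc1.[Li+].[Li+] | intermediate (not isolated)
8 | (1R,2S,5R)-5-methyl-2-(2-phenylpropan-2-yl)cyclohexyl (6E,10E)-6,10-dimethyl-3-oxotetradeca-6,10,13-trienoate | C=CC/C=C(\C)CC/C=C(\C)CCC(=O)CC(=O)O[C@@H]1C[C@H](C)CC[C@H]1C(C)(C)c1ccccc1 | intermediate
9 | monocyclic tertiary C10 radical (ring A closed, 4α-H, 5β-H, side chain still open) | C=CC/C=C(\C)CC[C@@H]1[C@@H](C(=O)O[C@@H]2C[C@H](C)CC[C@H]2C(C)(C)c2ccccc2)C(=O)CC[C]1C | intermediate (not isolated)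
10 | bicyclic tertiary C8 radical (rings A and B closed) | C[C]1CC[C@@H]2[C@@H](C(=O)O[C@@H]3C[C@H](C)CC[C@H]3C(C)(C)c3ccccc3)C(=O)CC[C@@]2(C)[C@@H]1CC=C | intermediate (not isolated)
11 | (1R,2S,5R)-5-methyl-2-(2-phenylpropan-2-yl)cyclohexyl (1R,4aR,5R,8aR)-4a-methyl-6-methylidene-2-oxo-5-(prop-2-en-1-yl)decahydronaphthalene-1-carboxylate | C=C1CC[C@@H]2[C@@H](C(=O)O[C@@H]3C[C@H](C)CC[C@H]3C(C)(C)c3ccccc3)C(=O)CC[C@@]2(C)[C@@H]1CC=C | intermediate
12 | (1R,2S,5R)-5-methyl-2-(2-phenylpropan-2-yl)cyclohexyl (1S,4aS,5R,8aS)-1,4a-dimethyl-6-methylidene-2-oxo-5-(prop-2-en-1-yl)decahydronaphthalene-1-carboxylate | C=C1CC[C@@H]2[C@](C)(C(=O)O[C@@H]3C[C@H](C)CC[C@H]3C(C)(C)c3ccccc3)C(=O)CC[C@@]2(C)[C@@H]1CC=C | intermediate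
13 | (1R,2R,4aS,5R,8aS)-1-(hydroxymethyl)-1,4a-dimethyl-6-methylidene-5-(prop-2-en-1-yl)decahydronaphthalen-2-ol | C=C1CC[C@@H]2[C@](C)(CO)[C@H](O)CC[C@@]2(C)[C@@H]1CC=C | intermediate
14 | (S)-3-hydroxy-γ-butyrolactone, (4S)-4-hydroxyoxolan-2-one | O=C1C[C@H](O)CO1 | starting material
15 | dilithium alkoxide–enolate dianion of 14 | [O-]C1=C[C@H]([O-])CO1.[Li+].[Li+] | intermediate (not isolated)
16 | (3S,4S)-3-[(dimethylamino)methyl]-4-hydroxyoxolan-2-one | CN(C)C[C@@H]1C(=O)OC[C@H]1O | intermediate
17 | [(3S,4S)-4-hydroxy-2-oxooxolan-3-yl]methyl-trimethylammonium iodide | C[N+](C)(C)C[C@@H]1C(=O)OC[C@H]1O.[I-] | intermediate (not isolated)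
18 | (S)-tulipalin B, (4S)-4-hydroxy-3-methylideneoxolan-2-one | C=C1C(=O)OC[C@H]1O | intermediate
19 | andrographolide | C=C1CC[C@@H]2[C@](C)(CO)[C@H](O)CC[C@@]2(C)[C@@H]1C/C=C1/C(=O)OC[C@H]1O | target

**Count and risk**

Total steps: 11. Longest linear sequence: 8 (steps 1, 2, 3, 5, 6, 7, 8, 11 from geranyl acetate).

Stereocentres: C5, C9 and C10 are set in step 6, C4 in step 7, C3 in step 8, C14 comes from 14, and the C12=C13 geometry is set in step 11.

Most likely to fail:

- **Step 6 (bicyclization).** The risks are over-oxidation of the still enolisable product 11, an exocyclic/endocyclic alkene mixture at C8, and incomplete facial control. The fallback moves the quaternary centre into the cascade. Compound F9, the enantiomer of 8 made from (+)-8-phenylmenthol F7 via its acetoacetate F8 as in steps 4 and 5, is C-methylated first (MeI, K2CO3, acetone) to the α-methyl β-keto ester (1S,2R,5S)-5-methyl-2-(2-phenylpropan-2-yl)cyclohexyl (6E,10E)-2,6,10-trimethyl-3-oxotetradeca-6,10,13-trienoate F1 (both epimers at the α-carbon, which becomes the radical centre). F1 is then cyclized with Mn(OAc)3·2H2O and Cu(OAc)2·H2O in AcOH at 25 °C without a lanthanide salt to give F10, the (+)-8-phenylmenthyl analogue of 12. The non-chelated tertiary radical reacts with the ester anti to the ketone oxygen, so the ester ends axial and the methyl equatorial, and the product cannot be oxidised further. Auxiliary control is weaker here, but the two ring series are diastereomers and separable on silica. This fallback sets out from 4 and F7 and comes back at 13 by reduction of F10 as in step 8, so step 7 is skipped.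

- **Step 11 (cross-metathesis).** The risks are low reactivity of the 1,1-disubstituted hydroxylated lactone alkene, isomerisation of 18, and E/Z mixtures. The fallback makes the C12=C13 bond by a Wittig reaction. Diol 13 is cleaved at the terminal alkene only (K2OsO2(OH)4 2 mol %, NaIO4, 2,6-lutidine, dioxane–water, 0 °C; the hindered C8 methylene reacts much more slowly) to the aldehyde 2-[(1R,4aS,5R,6R,8aS)-6-hydroxy-5-(hydroxymethyl)-5,8a-dimethyl-2-methylidenedecahydronaphthalen-1-yl]acetaldehyde F2. In parallel the dianion 15 made from 14 is quenched with CBr4 at −78 °C to the trans bromolactone (3S,4R)-3-bromo-4-hydroxyoxolan-2-one F3. PPh3 in MeCN converts F3 into [(4R)-4-hydroxy-2-oxooxolan-3-yl]triphenylphosphonium bromide F4, and Et3N in CH2Cl2 gives the stabilised ylide (4R)-4-hydroxy-3-(triphenyl-λ5-phosphanylidene)oxolan-2-one F5 in the flask. F5 olefinates F2 with the E selectivity typical of ester-stabilised ylides and tolerates the free hydroxyl groups. This fallback sets out from 13 (reagent branch from 14) and comes back at 19.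

- **Step 2 (allyl–vinyl coupling).** The risks are erosion of the E geometry through the π-allyl, branched coupling, or interference by the free alcohol. The fallback reverses the order and replaces palladium catalysis by copper-catalysed SN2 substitution. Geranyl acetate 1 is treated with vinylmagnesium bromide (CH2=CHMgBr) and Li2CuCl4 (3 mol %) in THF at −20 °C to give (4E)-5,9-dimethyldeca-1,4,8-triene F6. F6 is then oxidised at the terminal E-methyl group with catalytic SeO2 and t-BuOOH as in step 1; the internal trisubstituted alkene competes, so the yield is expected to be lower than in step 1. This fallback sets out from 1 and comes back at 3.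

Further compounds
F1 | step 6 | (1S,2R,5S)-5-methyl-2-(2-phenylpropan-2-yl)cyclohexyl (6E,10E)-2,6,10-trimethyl-3-oxotetradeca-6,10,13-trienoate (both C2 epimers) | C=CC/C=C(\C)CC/C=C(\C)CCC(=O)C(C)C(=O)O[C@H]1C[C@@H](C)CC[C@@H]1C(C)(C)c1ccccc1
F2 | step 11 | 2-[(1R,4aS,5R,6R,8aS)-6-hydroxy-5-(hydroxymethyl)-5,8a-dimethyl-2-methylidenedecahydronaphthalen-1-yl]acetaldehyde | C=C1CC[C@@H]2[C@](C)(CO)[C@H](O)CC[C@@]2(C)[C@@H]1CC=O
F3 | step 11 | (3S,4R)-3-bromo-4-hydroxyoxolan-2-one | Br[C@@H]1C(=O)OC[C@H]1O
F4 | step 11 | [(4R)-4-hydroxy-2-oxooxolan-3-yl]triphenylphosphonium bromide (C3 unassigned) | c1ccccc1[P+](c1ccccc1)(c1ccccc1)C1C(=O)OC[C@H]1O.[Br-]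
F5 | step 11 | (4R)-4-hydroxy-3-(triphenyl-λ5-phosphanylidene)oxolan-2-one | c1ccccc1P(c1ccccc1)(c1ccccc1)=C1C(=O)OC[C@H]1O
F6 | step 2 | (4E)-5,9-dimethyldeca-1,4,8-triene | C=CC/C=C(\C)CCC=C(C)C
F7 | step 6 | (+)-8-phenylmenthol, (1S,2R,5S)-5-methyl-2-(2-phenylpropan-2-yl)cyclohexan-1-ol | O[C@H]1C[C@@H](C)CC[C@@H]1C(C)(C)c1ccccc1
F8 | step 6 | (1S,2R,5S)-5-methyl-2-(2-phenylpropan-2-yl)cyclohexyl 3-oxobutanoate | CC(=O)CC(=O)O[C@H]1C[C@@H](C)CC[C@@H]1C(C)(C)c1ccccc1
F9 | step 6 | (1S,2R,5S)-5-methyl-2-(2-phenylpropan-2-yl)cyclohexyl (6E,10E)-6,10-dimethyl-3-oxotetradeca-6,10,13-trienoate | C=CC/C=C(\C)CC/C=C(\C)CCC(=O)CC(=O)O[C@H]1C[C@@H](C)CC[C@@H]1C(C)(C)c1ccccc1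
F10 | step 6 | (1S,2R,5S)-5-methyl-2-(2-phenylpropan-2-yl)cyclohexyl (1S,4aS,5R,8aS)-1,4a-dimethyl-6-methylidene-2-oxo-5-(prop-2-en-1-yl)decahydronaphthalene-1-carboxylate | C=C1CC[C@@H]2[C@](C)(C(=O)O[C@H]3C[C@@H](C)CC[C@@H]3C(C)(C)c3ccccc3)C(=O)CC[C@@]2(C)[C@@H]1CC=C
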